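I began from the substrate left over at the end of the run, since the flask's progress can be read from that remainder.

substrate 29 mM; acid 2.90 mM; time 20 s

    substrate + target → side product A (k1 = 1.06 L mol⁻¹ s⁻¹)
    substrate + weak acid → side product B (k2 = 4.66 L mol⁻¹ s⁻¹)
    substrate + acid → weak acid + acid + target (k3 = 47.7 L mol⁻¹ s⁻¹)
    weak acid ⇌ conjugate base + acid, settled at all times (K4 = 2.5 × 10⁻⁸ M)
    substrate → weak acid + target (k5 = 0.00190 s⁻¹)

- acid is the free proton; pH is minus the decimal logarithm of its molar concentration
- percent here means substrate units held: one side product A counts as two
- run time (flask): 20 s

- part of the substrate that has reacted at 20 s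
- pH of the solution at 20 s

The acid leaves the catalysed step as it entered, so I froze c(acid) at its charge. Even with the whole charge of substrate turned into weak acid, dissociation would free 2.50 × 10⁻⁴ mM, far less than the 2.90 mM present. I therefore expected the pH to stay at minus the decimal logarithm of that charge. The uncatalysed step, at 0.00190 s⁻¹, is far slower than the catalysed one at 0.138 s⁻¹, so I set it aside.

With c(acid) frozen, the catalysed step is pseudo-first-order, and I carried one quantity: the catalytic half-life, the natural logarithm of two divided by that catalysed rate, 5.01 s.

I reckoned the substrate two ways. By half-lives, the run lasts 3.99 of them, leaving 6.29%. By the starting rate kept up, 4.01 mM s⁻¹ would consume 80.2 mM in the run, more than the 29 mM charged. The two ways part, and the second cheats: it freezes c(substrate) too, and that falls. The side steps also take substrate, so I committed to 6.29% as a ceiling on the leftover.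

The forecast gave 98.6% reacted and a pH of 2.54, holding that “the weak acid barely dissociates at this proton level”.

The simulation gave 98.6% reacted and a pH of 2.54. In this flask the acid stood at 100% of its charge, and the 1.4% of substrate left lay below my ceiling. In this flask at 20.0 s, the half-life of substrate by its reaction with weak acid to side product B was 9.8 s, longer than the 5.01 s of the catalysed step.

In the neighbour flask with 0.72 mM of acid, the half-life becomes 20.2 s, which puts the ceiling at 50.3%. The computed neighbour flask kept 28% of its substrate, below that ceiling.

The numbers of this flask belong to no real substance; the rest is arithmetic.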